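The numbers in the tables come from a simulation for an exercise.

This flask is reckoned by its catalyst dose of 21.6 M·s, the charge of free catalyst times the time, with substrate, the limiting reagent, followed as the fraction of its charge left.

| flask | substrate | partner | scavenger | free catalyst | remark | time |
|---|---|---|---|---|---|---|
| Tuesday's | 0.23 M | 0.253 M | 0.345 M | 6 mM | run made earlier |  |
| Thursday's | 0.23 M | 0.253 M | 0.345 M | 9 mM | run made earlier |  |
| flask | 0.23 M | 0.253 M | 0.345 M | 12 mM |  | 30 min |

| run | time / min | substrate / % | target / % |
|---|---|---|---|
| Tuesday's | 2.50 | 94.8 | 3.0 |
| Tuesday's | 6.00 | 93.3 | 7.3 |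
| Tuesday's | 12.0 | 86.2 | 10.7 |
| Tuesday's | 20.0 | 79.6 | 18.5 |
| Thursday's | 1.33 | 97.3 | 1.6 |
| Thursday's | 3.00 | 94.5 | 4.1 |
| Thursday's | 8.00 | 87.9 | 10.8 |
| Thursday's | 20.0 | 69.9 | 26.8 |

(readings scatter by 1 percentage point)

1. part of the substrate that has reacted at 30 min
2. share of the unused partner that is free and not bound as idle adduct, at 30 min

- what was read earlier has a scatter of 1 percentage point, one standard deviation
- the earlier runs do not show how much of partner is bound; that part of a forecast is a guess

The runs differ in catalyst, and one pair of readings shares a dose: at 4.32 M·s, substrate stands at 86.2% in Tuesday's run and 87.9% in Thursday's, a gap comparable with the scatter of 1 percentage point. Thursday's last reading carries more dose than Tuesday's last, and this flask's dose is twice that reading's. If the pace per dose stays constant, the reacted fraction doubles, which puts the upper end of the bracket at 60.2%. If the pace falls in proportion to the substrate left, the fraction left squares, which puts the lower end at 51.1%. At Thursday's 8.00 min the two cases differ by 1.3 points, close to that scatter, so this reckoning commits to the middle, 55.7%; the runs do not show bound partner, so the free share of partner stays a guess.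

The forecast puts 50% reacted, in its words “about 50% remains a reasonable centre”, just below the bracket, and 55% of the unused partner free.

The flask gives 56.3% reacted, inside the bracket, with 92.4% of the unused partner free.

    substrate + free catalyst ⇌ catalyst intermediate A (K = 8.46 /M, k = 0.279 /M/s)
    catalyst intermediate A ⇌ catalyst intermediate B (K = 1.20, k = 0.0374 /s)
    partner + catalyst intermediate B → catalyst intermediate C (k = 1.80 /M/s)
    catalyst intermediate C → released group + catalyst intermediate D (k = 0.0224 /s)
    catalyst intermediate D → free catalyst + target (k = 0.0202 /s)
    partner + released group ⇌ idle adduct, settled at all times (K = 14.0 /M)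
    scavenger + released group → scavenged by-product (k = 0.0458 /M/s)

At 15.0 min the flask has received the dose of Thursday's last reading and holds 69.0% of substrate, against 69.9% read there. Between 3.00 min and 30.0 min substrate fell from 91.7% to 43.7% while free catalyst rose from 20.7% to 35.3% of its charge, the remainder sitting in the catalyst intermediates. Released group meanwhile passed to scavenged by-product, 0.109 M by the end, with idle adduct at 0.00953 M. A neighbour charged with 0.0030 M of free catalyst has a dose of 5.40 M·s, half of Thursday's last, so the straight line gives 15.0%, and that neighbour reacted 15.4%.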